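**Retrosynthetic overview**

1. Target 26 ⇐ acid deprotection of 25; 25 ⇐ deletion of the ring nitrogen of the 23-membered azacycle 21, a 23 → 22 ring contraction that forges the CH2–CH2 bond at the benzylic carbon of ring A.
2. Enabling feature: the benzylic CH2 on C-3 of ring A (the 1-hydroxy-5-aryloxybenzene ring) sits next to a plain chain CH2; written as ArCH2–NH–CH2R it is a benzylic amine, so the ring can be closed by C–N chemistry and the ring-A-stabilised benzyl radical formed on N2 loss makes the C–C bond.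
3. 21 ⇐ Fukuyama–Mitsunobu macrocyclisation of sulfonamide/benzylic alcohol 19 ⇐ LiAlH4 reduction of ester/nitrile 17 ⇐ Z-selective Wittig reaction of aldehyde 13.
4. 13 ⇐ cleavage of a terminal alkene; (R)-carbinol ⇐ Noyori transfer hydrogenation of aryl ketone 9 ⇐ octenyl Grignard addition to the ring B aldehyde 5.
5. 5 ⇐ Chan–Lam coupling of syringaldehyde 1 with boronic acid 2 (rings A and B bought intact); ring order: diaryl ether, then the 23-membered azacycle (step 13), then the 22-membered carbocycle (step 15).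

Key step: step 15

**Route**

Step 1
Reactants: 1 syringaldehyde (4-hydroxy-3,5-dimethoxybenzaldehyde); 2 [3-methoxy-5-(methoxycarbonyl)phenyl]boronic acid
Product: 3 methyl 3-(4-formyl-2,6-dimethoxyphenoxy)-5-methoxybenzoate
Conditions: Cu(OAc)2 (2 equiv), pyridine (5 equiv), 4 Å MS, CH2Cl2, dry air, rt; 2 in excess (2 equiv)
Reagents that add atoms: none
Why: Chan–Lam–Evans O-arylation runs at room temperature on doubly ortho-substituted phenols and leaves aldehyde and ester untouched, so the hindered 2,6-dimethoxyphenyl aryl ether should form without forcing conditions.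

Step 2
Reactants: 3 methyl 3-(4-formyl-2,6-dimethoxyphenoxy)-5-methoxybenzoate
Product: 4 methyl 3-(4-formyl-2,6-dihydroxyphenoxy)-5-hydroxybenzoate
Conditions: BBr3 (5 equiv), CH2Cl2, −78 → 0 °C; then H2O
Reagents that add atoms: none
Why: Lewis-acid ether cleavage with BBr3 should remove all three O-methyl groups while the diaryl ether, aldehyde and methyl ester survive at or below 0 °C, and it is placed here because no carbinol or alkene is present yet.

Step 3
Reactants: 4 methyl 3-(4-formyl-2,6-dihydroxyphenoxy)-5-hydroxybenzoate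
Product: 5 methyl 3-[4-formyl-2,6-bis(methoxymethoxy)phenoxy]-5-(methoxymethoxy)benzoate
Conditions: MOMCl (4 equiv), i-Pr2NEt, CH2Cl2, 0 °C → rt
Reagents that add atoms: chloromethyl methyl ether (MOMCl), COCCl
Why: O-alkylation of the three phenols gives acetal ethers that should withstand Grignard, hydride, ylide, Mitsunobu and thiolate chemistry and leave in dilute acid at the end.

Step 4
Reactants: 5 methyl 3-[4-formyl-2,6-bis(methoxymethoxy)phenoxy]-5-(methoxymethoxy)benzoate; 6 8-bromooct-1-ene
Product: 8 racemic methyl 3-[4-(1-hydroxynon-8-en-1-yl)-2,6-bis(methoxymethoxy)phenoxy]-5-(methoxymethoxy)benzoate, via oct-7-en-1-ylmagnesium bromide 7 (not isolated)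
Conditions: 6, Mg, THF, rt; then 5, THF, −78 °C; aq NH4Cl
Reagents that add atoms: none
Why: Grignard addition at −78 °C should be selective for the aldehyde over the methyl benzoate, and the racemic carbinol is corrected by the oxidation/asymmetric reduction that follows.

Step 5
Reactants: 8 racemic methyl 3-[4-(1-hydroxynon-8-en-1-yl)-2,6-bis(methoxymethoxy)phenoxy]-5-(methoxymethoxy)benzoate
Product: 9 methyl 3-[2,6-bis(methoxymethoxy)-4-(non-8-enoyl)phenoxy]-5-(methoxymethoxy)benzoate
Conditions: Dess–Martin periodinane, NaHCO3, CH2Cl2, rt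
Reagents that add atoms: none
Why: Dess–Martin oxidation converts the benzylic alcohol into the aryl ketone under neutral conditions that spare the acetals and the terminal alkene.

Step 6
Reactants: 9 methyl 3-[2,6-bis(methoxymethoxy)-4-(non-8-enoyl)phenoxy]-5-(methoxymethoxy)benzoate
Product: 10 methyl 3-[4-[(1R)-1-hydroxynon-8-en-1-yl]-2,6-bis(methoxymethoxy)phenoxy]-5-(methoxymethoxy)benzoate
Conditions: RuCl(p-cymene)[(R,R)-TsDPEN] (2 mol%), HCO2H/Et3N (1:1), DMF, 40 °C
Reagents that add atoms: none
Why: Noyori asymmetric transfer hydrogenation of an aryl alkyl ketone without ortho substituents with the (R,R)-TsDPEN ruthenium catalyst should deliver hydride to the face that gives the (R)-1-arylalkanol (same sense as (R)-1-phenylethanol from acetophenone), and unlike a borane reduction it leaves the terminal alkene alone.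

Step 7
Reactants: 10 methyl 3-[4-[(1R)-1-hydroxynon-8-en-1-yl]-2,6-bis(methoxymethoxy)phenoxy]-5-(methoxymethoxy)benzoate
Product: 11 methyl 3-[4-[(1R)-1-(tert-butyldimethylsilyloxy)non-8-en-1-yl]-2,6-bis(methoxymethoxy)phenoxy]-5-(methoxymethoxy)benzoate
Conditions: TBSCl, imidazole, DMF, rt
Reagents that add atoms: tert-butyldimethylsilyl chloride (TBSCl), CC(C)(C)[Si](C)(C)Cl
Why: Silylation masks the secondary carbinol so that it cannot be activated in the later Mitsunobu ring closure, and the configuration is untouched because no bond to the stereocentre is broken.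

Step 8
Reactants: 11 methyl 3-[4-[(1R)-1-(tert-butyldimethylsilyloxy)non-8-en-1-yl]-2,6-bis(methoxymethoxy)phenoxy]-5-(methoxymethoxy)benzoate
Product: 13 methyl 3-[4-[(1R)-1-(tert-butyldimethylsilyloxy)-8-oxooctyl]-2,6-bis(methoxymethoxy)phenoxy]-5-(methoxymethoxy)benzoate, via vicinal diol 12 (not isolated)
Conditions: OsO4 (2 mol%), NaIO4 (4 equiv), 2,6-lutidine, 1,4-dioxane/H2O (3:1), rt
Reagents that add atoms: osmium tetroxide, O=[Os](=O)(=O)=O (catalytic oxygen carrier); sodium periodate, [Na+].[O-]I(=O)(=O)=O (stoichiometric oxidant)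
Why: Lemieux–Johnson cleavage (dihydroxylation, then periodate glycol cleavage) acts on the only alkene and gives the aldehyde, with lutidine buffering the acetals and the silyl ether.

Step 9
Reactants: 14 5-bromopentanenitrile
Product: 15 (4-cyanobutyl)triphenylphosphonium bromide
Conditions: PPh3, MeCN, reflux
Reagents that add atoms: triphenylphosphine, c1ccc(cc1)P(c1ccccc1)c1ccccc1
Why: SN2 quaternisation of triphenylphosphine by a primary bromide is a standard phosphonium salt synthesis.

Step 10
Reactants: 13 methyl 3-[4-[(1R)-1-(tert-butyldimethylsilyloxy)-8-oxooctyl]-2,6-bis(methoxymethoxy)phenoxy]-5-(methoxymethoxy)benzoate; 15 (4-cyanobutyl)triphenylphosphonium bromide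
Product: 17 methyl 3-[4-[(1R,8Z)-1-(tert-butyldimethylsilyloxy)-12-cyanododec-8-en-1-yl]-2,6-bis(methoxymethoxy)phenoxy]-5-(methoxymethoxy)benzoate, via phosphonium ylide 16 (not isolated)
Conditions: 15, NaHMDS, THF, −78 °C; then 13, −78 °C → rt
Reagents that add atoms: none
Why: A salt-free Wittig reaction of an unstabilised ylide with an aliphatic aldehyde should give the Z alkene through the kinetically preferred cis-oxaphosphetane, while the aryl ester and the nitrile are inert at low temperature.

Step 11
Reactants: 17 methyl 3-[4-[(1R,8Z)-1-(tert-butyldimethylsilyloxy)-12-cyanododec-8-en-1-yl]-2,6-bis(methoxymethoxy)phenoxy]-5-(methoxymethoxy)benzoate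
Product: 18 [3-[4-[(1R,8Z)-13-amino-1-(tert-butyldimethylsilyloxy)tridec-8-en-1-yl]-2,6-bis(methoxymethoxy)phenoxy]-5-(methoxymethoxy)phenyl]methanol
Conditions: LiAlH4, THF, 0 °C → rt; Fieser work-up
Reagents that add atoms: none
Why: LiAlH4 reduces the ester to the benzylic alcohol and the nitrile to the primary amine in one operation, and the silyl ether, the acetals and the isolated Z alkene should not react.

Step 12
Reactants: 18 [3-[4-[(1R,8Z)-13-amino-1-(tert-butyldimethylsilyloxy)tridec-8-en-1-yl]-2,6-bis(methoxymethoxy)phenoxy]-5-(methoxymethoxy)phenyl]methanol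
Product: 19 N-[(5Z,13R)-13-(tert-butyldimethylsilyloxy)-13-[4-[3-(hydroxymethyl)-5-(methoxymethoxy)phenoxy]-3,5-bis(methoxymethoxy)phenyl]tridec-5-en-1-yl]-2-nitrobenzenesulfonamide
Conditions: 2-nitrobenzenesulfonyl chloride (1.05 equiv), Et3N, CH2Cl2, 0 °C
Reagents that add atoms: 2-nitrobenzenesulfonyl chloride (NsCl), O=S(=O)(Cl)c1ccccc1[N+](=O)[O-]
Why: N-sulfonylation of the primary amine, which is far more nucleophilic than the benzylic alcohol, gives the Fukuyama sulfonamide whose N–H is acidic enough for a Mitsunobu alkylation.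

Step 13
Reactants: 19 N-[(5Z,13R)-13-(tert-butyldimethylsilyloxy)-13-[4-[3-(hydroxymethyl)-5-(methoxymethoxy)phenoxy]-3,5-bis(methoxymethoxy)phenyl]tridec-5-en-1-yl]-2-nitrobenzenesulfonamide
Product: 20 N-(2-nitrophenylsulfonyl) 23-membered azacycle (ring A CH2–N(Ns)–(CH2)4–CH=CH(Z)–(CH2)6–(R)-CH(OTBS)–ring B; rings joined by the diaryl ether; three MOM ethers)
Conditions: PPh3, DIAD, toluene/THF, 0.002 M (slow addition of 19), rt
Reagents that add atoms: none
Why: The intramolecular Fukuyama–Mitsunobu alkylation of the sulfonamide by the primary benzylic alcohol is an established way to close large-ring amines under high dilution, the sulfonyl group prevents over-alkylation, and the silylated secondary carbinol cannot compete.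

Step 14
Reactants: 20 N-(2-nitrophenylsulfonyl) 23-membered azacycle
Product: 21 23-membered macrocyclic secondary amine (ring A CH2–NH–(CH2)4–CH=CH(Z)–(CH2)6–(R)-CH(OTBS)–ring B; three MOM ethers)
Conditions: PhSH, K2CO3, MeCN, rt
Reagents that add atoms: none
Why: Fukuyama denosylation (thiolate addition to the nitroarene, Meisenheimer complex, loss of SO2) frees the amine under conditions to which the acetals, the silyl ether and the alkene are inert.

Step 15
Reactants: 21 23-membered macrocyclic secondary amine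
Product: 25 22-membered carbocycle; tris(methoxymethyl) ether and TBS ether of the target (R carbinol; Z alkene), via N-amino amide adduct 22 (not isolated), via isodiazene 23 (not isolated), via benzyl alkyl diradical 24 (not isolated)
Conditions: N-(benzyloxy)-N-(pivaloyloxy)-4-(trifluoromethyl)benzamide (1.5 equiv), THF (0.05 M), 45 °C
Reagents that add atoms: none
Why: The secondary amine of 21 attacks the amide nitrogen of the anomeric amide and displaces pivalate to give the N-amino-N-benzyloxy amide 22, which expels benzyl 4-(trifluoromethyl)benzoate to give the 1,1-diazene (isodiazene) 23; loss of N2 then gives the singlet benzyl/primary-alkyl radical pair 24, which recombines to the CH2–CH2 bond. The closest known reaction type is the nitrogen deletion of N-benzyl secondary amines (acyclic N-benzyl-N-alkylamines and cyclic 2-aryl or benzo-fused azacycles) with this reagent, the modern form of the Overberger–Lombardino 1,1-diazene extrusion. The 22-membered carbocycle is closed by ring contraction of the 23-membered azacycle: the two carbons are born about 2.5 Å apart on either side of the departing N2, so closure is a geminate radical–radical recombination and not an end-to-end macrocyclisation. No stereocentre is formed, and the remote, silylated (R)-carbinol and the Z alkene are not part of the reacting array. The step needs recombination to outrun 5-exo cyclisation of the hex-5-enyl-type chain radical onto the Z alkene, disproportionation, and tautomerisation of the isodiazene to a hydrazone; the benzylic CH2 of ring A should secure this by making N2 loss fast and the pair a contact singlet pair that collapses well within the time a 5-exo closure needs, and the meta (not ortho or para) oxygens of ring A open no quinone-methide channel. All O–H groups are capped, so neither the reagent nor the radical pair meets an acidic or easily abstracted hydrogen.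

Step 16
Reactants: 25 22-membered carbocycle; tris(methoxymethyl) ether and TBS ether of the target
Product: 26 target macrocyclic diaryl ether CNP0316989.2 (R carbinol; Z alkene)
Conditions: 3 M aq HCl/THF (1:3), rt → 40 °C
Reagents that add atoms: none
Why: Acid hydrolysis removes the three aryl MOM acetals and the silyl ether in one operation, and the (R)-carbinol should persist because its ring carries only meta oxygens and a twisted para aryloxy group, so the benzylic cation is poorly stabilised and water is the only nucleophile present.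

**Compound list**

1 | syringaldehyde (4-hydroxy-3,5-dimethoxybenzaldehyde) | COc1cc(C=O)cc(OC)c1O | starting material
2 | [3-methoxy-5-(methoxycarbonyl)phenyl]boronic acid | COC(=O)c1cc(OC)cc(B(O)O)c1 | starting material
3 | methyl 3-(4-formyl-2,6-dimethoxyphenoxy)-5-methoxybenzoate | COC(=O)c1cc(OC)cc(Oc2c(OC)cc(C=O)cc2OC)c1 | intermediate
4 | methyl 3-(4-formyl-2,6-dihydroxyphenoxy)-5-hydroxybenzoate | COC(=O)c1cc(O)cc(Oc2c(O)cc(C=O)cc2O)c1 | intermediate
5 | methyl 3-[4-formyl-2,6-bis(methoxymethoxy)phenoxy]-5-(methoxymethoxy)benzoate | COC(=O)c1cc(OCOC)cc(Oc2c(OCOC)cc(C=O)cc2OCOC)c1 | intermediate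
6 | 8-bromooct-1-ene | C=CCCCCCCBr | starting material
7 | oct-7-en-1-ylmagnesium bromide (not isolated) | C=CCCCCCC[Mg]Br | intermediate
8 | racemic methyl 3-[4-(1-hydroxynon-8-en-1-yl)-2,6-bis(methoxymethoxy)phenoxy]-5-(methoxymethoxy)benzoate | COC(=O)c1cc(OCOC)cc(Oc2c(OCOC)cc(C(O)CCCCCCC=C)cc2OCOC)c1 | intermediate
9 | methyl 3-[2,6-bis(methoxymethoxy)-4-(non-8-enoyl)phenoxy]-5-(methoxymethoxy)benzoate | COC(=O)c1cc(OCOC)cc(Oc2c(OCOC)cc(C(=O)CCCCCCC=C)cc2OCOC)c1 | intermediate
10 | methyl 3-[4-[(1R)-1-hydroxynon-8-en-1-yl]-2,6-bis(methoxymethoxy)phenoxy]-5-(methoxymethoxy)benzoate | COC(=O)c1cc(OCOC)cc(Oc2c(OCOC)cc([C@H](O)CCCCCCC=C)cc2OCOC)c1 | intermediate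
11 | methyl 3-[4-[(1R)-1-(tert-butyldimethylsilyloxy)non-8-en-1-yl]-2,6-bis(methoxymethoxy)phenoxy]-5-(methoxymethoxy)benzoate | COC(=O)c1cc(OCOC)cc(Oc2c(OCOC)cc([C@H](O[Si](C)(C)C(C)(C)C)CCCCCCC=C)cc2OCOC)c1 | intermediate
12 | methyl 3-[4-[(1R)-1-(tert-butyldimethylsilyloxy)-8,9-dihydroxynonyl]-2,6-bis(methoxymethoxy)phenoxy]-5-(methoxymethoxy)benzoate (C-8 epimers; not isolated) | COC(=O)c1cc(OCOC)cc(Oc2c(OCOC)cc([C@H](O[Si](C)(C)C(C)(C)C)CCCCCCC(O)CO)cc2OCOC)c1 | intermediate
13 | methyl 3-[4-[(1R)-1-(tert-butyldimethylsilyloxy)-8-oxooctyl]-2,6-bis(methoxymethoxy)phenoxy]-5-(methoxymethoxy)benzoate | COC(=O)c1cc(OCOC)cc(Oc2c(OCOC)cc([C@H](O[Si](C)(C)C(C)(C)C)CCCCCCC=O)cc2OCOC)c1 | intermediate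
14 | 5-bromopentanenitrile | N#CCCCCBr | starting material
15 | (4-cyanobutyl)triphenylphosphonium bromide | N#CCCCC[P+](c1ccccc1)(c1ccccc1)c1ccccc1.[Br-] | intermediate
16 | (4-cyanobutylidene)triphenylphosphorane (not isolated) | N#CCCCC=P(c1ccccc1)(c1ccccc1)c1ccccc1 | intermediate
17 | methyl 3-[4-[(1R,8Z)-1-(tert-butyldimethylsilyloxy)-12-cyanododec-8-en-1-yl]-2,6-bis(methoxymethoxy)phenoxy]-5-(methoxymethoxy)benzoate | COC(=O)c1cc(OCOC)cc(Oc2c(OCOC)cc([C@H](O[Si](C)(C)C(C)(C)C)CCCCCC/C=C\CCCC#N)cc2OCOC)c1 | intermediate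
18 | [3-[4-[(1R,8Z)-13-amino-1-(tert-butyldimethylsilyloxy)tridec-8-en-1-yl]-2,6-bis(methoxymethoxy)phenoxy]-5-(methoxymethoxy)phenyl]methanol | OCc1cc(OCOC)cc(Oc2c(OCOC)cc([C@H](O[Si](C)(C)C(C)(C)C)CCCCCC/C=C\CCCCN)cc2OCOC)c1 | intermediate
19 | N-[(5Z,13R)-13-(tert-butyldimethylsilyloxy)-13-[4-[3-(hydroxymethyl)-5-(methoxymethoxy)phenoxy]-3,5-bis(methoxymethoxy)phenyl]tridec-5-en-1-yl]-2-nitrobenzenesulfonamide | OCc1cc(OCOC)cc(Oc2c(OCOC)cc([C@H](O[Si](C)(C)C(C)(C)C)CCCCCC/C=C\CCCCNS(=O)(=O)c3ccccc3[N+](=O)[O-])cc2OCOC)c1 | intermediate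
20 | N-(2-nitrophenylsulfonyl) 23-membered azacycle (R carbinol TBS ether; Z alkene; three MOM ethers) | O=S(=O)(c1ccccc1[N+](=O)[O-])N1Cc2cc(OCOC)cc(c2)Oc2c(OCOC)cc(cc2OCOC)[C@H](O[Si](C)(C)C(C)(C)C)CCCCCC/C=C\CCCC1 | intermediate
21 | 23-membered macrocyclic secondary amine (R carbinol TBS ether; Z alkene; three MOM ethers) | N1Cc2cc(OCOC)cc(c2)Oc2c(OCOC)cc(cc2OCOC)[C@H](O[Si](C)(C)C(C)(C)C)CCCCCC/C=C\CCCC1 | intermediate
22 | N-amino-N-benzyloxy-4-(trifluoromethyl)benzamide adduct of 21 (not isolated) | O=C(c1ccc(cc1)C(F)(F)F)N(OCc1ccccc1)N1Cc2cc(OCOC)cc(c2)Oc2c(OCOC)cc(cc2OCOC)[C@H](O[Si](C)(C)C(C)(C)C)CCCCCC/C=C\CCCC1 | intermediate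
23 | macrocyclic isodiazene (1,1-diazene) of 21 (not isolated) | [N-]=[N+]1Cc2cc(OCOC)cc(c2)Oc2c(OCOC)cc(cc2OCOC)[C@H](O[Si](C)(C)C(C)(C)C)CCCCCC/C=C\CCCC1 | intermediate
24 | benzyl/primary alkyl diradical after N2 loss (not isolated) | [CH2]c1cc(OCOC)cc(Oc2c(OCOC)cc([C@H](O[Si](C)(C)C(C)(C)C)CCCCCC/C=C\CCC[CH2])cc2OCOC)c1 | intermediate
25 | 22-membered carbocycle; tris(methoxymethyl) ether and TBS ether of the target (R; Z) | C1c2cc(OCOC)cc(c2)Oc2c(OCOC)cc(cc2OCOC)[C@H](O[Si](C)(C)C(C)(C)C)CCCCCC/C=C\CCCC1 | intermediate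
26 | target CNP0316989.2 (R carbinol; Z alkene) | Oc1cc2cc(c1)Oc1c(O)cc(cc1O)[C@H](O)CCCCCC/C=C\CCCCC2 | target

**Step count and risks**

Total step count: 16. Longest linear sequence: 15 steps (steps 1–8 and 10–16, from 1 to 26); step 9 is a one-step side branch.

Steps most likely to fail:

Step 15 (nitrogen deletion). The radical pair may leave the geminate recombination path: 5-exo closure of the chain radical onto the Z alkene, disproportionation of the two radical ends, or tautomerisation of the isodiazene to a hydrazone before N2 is lost. The fallback closes the same CH2–CH2 bond by polar chemistry; it sets out from aldehyde 13 and returns to the route at 25. Wittig reaction of 13 with the ylide of commercial (4-carboxybutyl)triphenylphosphonium bromide (NaHMDS, THF, −78 °C → rt) should give the Z acid ester F1. LiAlH4 then reduces both carbonyl groups to the diol F2, and CBr4/PPh3 gives the dibromide F3. PhSO2Na (1 equiv, DMF, 0 °C) should substitute only the benzylic bromide and give the sulfone bromide F4. KHMDS in THF under high dilution closes the 22-membered ring by alkylation of the benzylic sulfonyl carbanion with the primary bromide, giving the macrocyclic sulfone F5. Mg in MeOH removes the sulfonyl group reductively and gives 25.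

Step 1 (diaryl ether). O-arylation of the doubly ortho-substituted, electron-poor phenoxide may be too slow, so that protodeboronation and oxidative homocoupling of the boronic acid consume 2 first. The fallback is a metal-free arylation with a diaryl-λ3-iodane; it sets out from 1 and 2 and returns at 3. Iododeboronation of 2 (I2, K2CO3, MeCN, 80 °C) gives methyl 3-iodo-5-methoxybenzoate F6. One-pot oxidation and arene capture (mCPBA, TsOH·H2O, MeCN; then 1,3,5-trimethoxybenzene) gives the aryl(2,4,6-trimethoxyphenyl)iodonium tosylate F7. Treatment of 1 with t-BuOK and F7 in THF at 40 °C should transfer the ester-bearing aryl group selectively to the hindered phenoxide and give 3.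

Step 13 (macrocyclisation). Intermolecular N-alkylation may outrun the 23-membered ring closure and give oligomers, or the activated benzylic oxyphosphonium ion may be intercepted before the sulfonamide reaches it. The fallback closes the ring by reversible imine formation instead; it sets out from amino alcohol 18 and returns at 21, bypassing 19 and 20. Activated MnO2 (CH2Cl2, 4 Å MS, 0.002 M) oxidises only the primary benzylic alcohol to the amino aldehyde F8, which condenses in the flask to the macrocyclic imine F9 under thermodynamic control. NaBH4 in MeOH reduces F9 to 21.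

Further compounds
F1 | step 15 | (5Z,13R)-13-(tert-butyldimethylsilyloxy)-13-[4-[3-(methoxycarbonyl)-5-(methoxymethoxy)phenoxy]-3,5-bis(methoxymethoxy)phenyl]tridec-5-enoic acid | COC(=O)c1cc(OCOC)cc(Oc2c(OCOC)cc([C@H](O[Si](C)(C)C(C)(C)C)CCCCCC/C=C\CCCC(=O)O)cc2OCOC)c1
F2 | step 15 | (5Z,13R)-13-(tert-butyldimethylsilyloxy)-13-[4-[3-(hydroxymethyl)-5-(methoxymethoxy)phenoxy]-3,5-bis(methoxymethoxy)phenyl]tridec-5-en-1-ol | OCc1cc(OCOC)cc(Oc2c(OCOC)cc([C@H](O[Si](C)(C)C(C)(C)C)CCCCCC/C=C\CCCCO)cc2OCOC)c1
F3 | step 15 | dibromide of F2 (benzylic bromide on ring A and primary bromide at the chain end) | BrCc1cc(OCOC)cc(Oc2c(OCOC)cc([C@H](O[Si](C)(C)C(C)(C)C)CCCCCC/C=C\CCCCBr)cc2OCOC)c1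
F4 | step 15 | benzylic phenyl sulfone with primary bromide at the chain end | O=S(=O)(Cc1cc(OCOC)cc(Oc2c(OCOC)cc([C@H](O[Si](C)(C)C(C)(C)C)CCCCCC/C=C\CCCCBr)cc2OCOC)c1)c1ccccc1
F5 | step 15 | 22-membered carbocycle bearing a phenylsulfonyl group on the ring A benzylic carbon (epimers) | O=S(=O)(c1ccccc1)C1c2cc(OCOC)cc(c2)Oc2c(OCOC)cc(cc2OCOC)[C@H](O[Si](C)(C)C(C)(C)C)CCCCCC/C=C\CCCC1
F6 | step 1 | methyl 3-iodo-5-methoxybenzoate | COC(=O)c1cc(OC)cc(I)c1
F7 | step 1 | [3-methoxy-5-(methoxycarbonyl)phenyl](2,4,6-trimethoxyphenyl)iodonium 4-methylbenzenesulfonate | COC(=O)c1cc(OC)cc([I+]c2c(OC)cc(OC)cc2OC)c1.Cc1ccc(cc1)S(=O)(=O)[O-]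
F8 | step 13 | 3-[4-[(1R,8Z)-13-amino-1-(tert-butyldimethylsilyloxy)tridec-8-en-1-yl]-2,6-bis(methoxymethoxy)phenoxy]-5-(methoxymethoxy)benzaldehyde | O=Cc1cc(OCOC)cc(Oc2c(OCOC)cc([C@H](O[Si](C)(C)C(C)(C)C)CCCCCC/C=C\CCCCN)cc2OCOC)c1
F9 | step 13 | 23-membered macrocyclic imine (ring A CH=N–chain) | N1=Cc2cc(OCOC)cc(c2)Oc2c(OCOC)cc(cc2OCOC)[C@H](O[Si](C)(C)C(C)(C)C)CCCCCC/C=C\CCCC1
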